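# Proposed synthesis of (2S)-6-geranyl-5,7-dihydroxy-2-(3-hydroxy-4-methoxyphenyl)chroman-4-one (20)

Abbreviations: geranyl = (2E)-3,7-dimethylocta-2,6-dien-1-yl; MOM = methoxymethyl; TIPS = triisopropylsilyl; TBS = tert-butyldimethylsilyl.

## The problem

- The target 20 is a flavanone whose ring A is a fully differentiated phloroglucinol. The geranyl chain must sit on C6, between the 5- and 7-oxygens and para to O1. The C8 isomer is the trap, because the three ring A oxygens are equivalent until one of them is singled out as O1.
- C2 is the only stereocentre, so no other centre can control it and its (S) configuration has to come from a catalyst or reagent.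
- C2 is fragile. Base opens ring C by retro-oxa-Michael reaction to the chalcone. Acid can ionise the O1–C2 bond, because C2 is a para-methoxybenzylic ether carbon.
- The geranyl chain has two trisubstituted alkenes, one of fixed (E) geometry. This rules out hydrogenolysis and strong electrophiles, and strong acid would cyclise the chain onto the flanking phenols.
- Three phenols must be protected with groups that come off without base and without hydrogen.
- The feature that opens the key step is that C3 and C4 are the only ring C atoms not already bonded to an aromatic ring or to O1. C2 can carry C3 as the vinyl group of a branched allyl aryl ether. C4 can sit on C4a as a 1-ethoxyvinyl group. The O1–C8a–C4a edge of ring A then holds the two alkenes in place to form C3=C4 by ring-closing metathesis, and the enol ether produced is the C4 ketone in masked form.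

## Retrosynthesis

**20 from 18.** The C4 carbonyl and the three phenols are uncovered last, from the 4-ethoxy-2H-chromene 18, by aqueous acid through the tris-MOM flavanone 19. MOM ethers are preferred to benzyl ethers (hydrogenolysis would saturate the chain) and to silyl ethers (fluoride is basic enough to open the flavanone). The forward reaction must hydrolyse an enol ether and three acetals without cyclising the geranyl group.

**18 from 17.** The C3=C4 bond is cut by a retro-metathesis to the diene 17, which carries a vinyl group on C2 and a 1-ethoxyvinyl group on C4a. This cut is preferred to the chalcone-type closure of O1–C2, which would have to create the stereocentre under basic, reversible conditions. It leaves an acyclic aryl ether in which the stereocentre is already in place. The forward reaction must select two of four alkenes.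

**17 from 16.** The enol ether CH2 is removed to give the ethyl benzoate 16, made in the forward sense by titanium methylenation.
- A Stille coupling of an aryl iodide after the ether is in place was rejected. The arylpalladium intermediate would sit ortho to the allyl ether, and 5-exo carbopalladation to a benzofuran is expected to outrun transmetalation from tin. Zerovalent palladium can also ionise the electron-rich 1-arylallyl aryl ether.
- Coupling before the ether is formed was rejected too, because an ortho-(1-ethoxyvinyl)phenol is expected to be too acid-labile to handle.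
- The ester is inert during the etherification and becomes the enol ether only when it is needed.

**16 from 9 and 14.** The O1–C2 bond is cut to the salicylate 9 and the linear cinnamyl ethyl carbonate 14. Iridium-catalysed branched-selective allylic etherification forms this bond and sets C2 in one operation, through the lithium aryloxide 15. The ethyl carbonate is matched to the ethyl ester so that liberated ethoxide cannot scramble the ester. The forward reaction needs branched selectivity and face selectivity with an electron-rich cinnamyl unit.

**9 from 8 from 7.** The C4a–C4 bond is cut to the ortho-iodophenol 8 (alkoxycarbonylation), and the C–I bond to the phenol 7. The two ortho positions of 7 are equivalent and the para position is blocked, so the iodination has only one possible site.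

**7 from 6, and 6 from 3 and 4.** The C6–C1'' bond is cut to the silyl ether 3 and geranyl bromide 4, through the aryllithium 5. In 3 the future O1 carries TIPS and the other two oxygens carry MOM. Only the C–H between the two MOM ethers is doubly activated for lithiation, so the chain is placed para to O1 by design. Fluoride then frees the O1 phenol alone. Compound 3 comes from phloroglucinol 1 through the bis-MOM ether 2.

**14 from 10.** The carbonate 14 is cut back through the cinnamyl alcohol 13 and the cinnamate 12 (olefination) to the MOM-protected aldehyde 11 and isovanillin 10. The (E) geometry needed for the iridium step is set by the Horner–Wadsworth–Emmons reaction.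

## Roads not taken

**Alternative 1: the geranyl chain built by carboalumination and benzylic coupling.**
- Cut: C1''–C2'' and C3''–CH3 of the side chain.
- Key step: 6-methylhept-5-en-1-yne A3 adds AlMe3 under Cp2ZrCl2 to give the (E)-alkenylalane A4. Pd(PPh3)4 then couples A4 with the benzyl chloride A2 to give the silyl ether A1, which is the same substance as 6.
- Merits: the (E) alkene is created by syn addition, the allyl terminus cannot transpose, and the chain can be varied.
- Weak points: it solves only the side chain. A2 needs about three extra operations from 3 (formylation of 5, reduction, chlorination) and is a doubly ortho-oxygenated benzylic chloride that ionises easily. Excess AlMe3 must coexist with two MOM acetals.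
- Comparison: it is better on regiochemical certainty at the allyl terminus. Against that, the chosen plan makes 6 in one step from 3 with the geometry bought in, and attack at the other terminus of geranyl bromide would have to form a quaternary carbon.

**Alternative 2: ring A grown on a chiral dihydropyranone.**
- Cut: C4a–C5 and C8–C8a.
- Key step: the geranyl-bearing bis(silyloxy)diene A6 adds across the sulfinyl-activated double bond of the (S)-dihydropyranone A7. Sulfoxide elimination and loss of the methoxy group from the ketene acetal carbon aromatise the new ring to the flavanone A5.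
- Merits: it is convergent. The geranyl position is fixed by the diene, so no oxygen has to be differentiated. A5 already has free 5- and 7-hydroxyls.
- Weak points: the second bond must join two fully substituted carbons. A7 is a vinylogous ester and a poor acceptor. The heat and the sulfenic acid released act on a β-aryloxy ketone that can open by elimination, which puts C2 at risk. The diene with a central geranyl group and the sulfinyl pyranone are both untested partners, and one MOM group still has to come off.
- Comparison: this road is better on convergence and on ring A regiochemistry, where the chosen plan spends six steps. The chosen plan offers known reaction classes in every step and a C2 centre that never sees more than 65 °C or base.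

**Alternative 3: rhodium carbene C–H insertion.**
- Cut: C2–C3.
- Key step: Rh2(PTTL)4 (whichever enantiomer gives the required C2 configuration) decomposes the diazoketone A9. The carbene carbon inserts into the benzylic C–H bond next to O1, closing ring C and setting C2 to give the tris-TBS flavanone A8.
- Merits: ring closure and stereocentre come in one step, directly at the ketone oxidation level. The chosen plan needs three steps (11 to 13) for the same result.
- Weak points: an acceptor-only carbene is unselective. The ether oxygen lies five atoms from the carbene carbon, so oxonium ylide formation with a [1,2]-shift to a benzofuranone competes. Cyclopropanation of the geranyl alkenes and addition to ring B are further outlets. Enantioselectivity of such six-membered insertions is usually moderate. Removing TBS with fluoride brings in the base that opens flavanones.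
- Comparison: this road is shorter at the end. The chosen plan separates the setting of C2, by a well-understood catalyst, from a ring closure that cannot touch it.

Key step: step 13

## Route

Assumption: the iridium–phosphoramidite catalyst is taken to follow the usual facial model, in which the (Ra,R,R) ligand gives (R)-1-arylallyl aryl ethers from (E)-cinnamyl carbonates. The (Sa,S,S) ligand L is therefore specified for the (S) ether, and its antipode would be used if the sense proved opposite. L = (Sa,S,S)-O,O'-(1,1'-binaphthyl-2,2'-diyl)-N,N-bis(1-phenylethyl)phosphoramidite.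

Step 1
Reactants: 1 phloroglucinol
Product: 2 3,5-bis(methoxymethoxy)phenol
Conditions: MOMCl (2.0 equiv), i-Pr2NEt, DMF, 0 °C → rt
Reagents that add atoms: chloromethyl methyl ether, COCCl
Why: O-Alkylation (acetal ether formation) of a symmetric triphenol, so only one bis-ether can form; it should be the main component of a statistical mixture from which the mono- and tris-ethers are separated.

Step 2
Reactants: 2 3,5-bis(methoxymethoxy)phenol
Product: 3 [3,5-bis(methoxymethoxy)phenoxy]triisopropylsilane
Conditions: TIPSCl, imidazole, DMF, rt
Reagents that add atoms: chlorotriisopropylsilane, CC(C)[Si](Cl)(C(C)C)C(C)C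
Why: Phenol silylation; the TIPS ether marks the future O1, is cleaved by fluoride beside MOM, and is too bulky to direct lithiation or to migrate to carbon.

Step 3
Reactants: 3 [3,5-bis(methoxymethoxy)phenoxy]triisopropylsilane; 4 geranyl bromide
Product: 6 triisopropyl[4-geranyl-3,5-bis(methoxymethoxy)phenoxy]silane, via aryllithium 5 (not isolated)
Conditions: n-BuLi, THF, 0 °C; CuI (10 mol%), 4, −78 → 0 °C
Reagents that add atoms: none
Why: Directed ortho-metalation at the only C–H flanked by two MOM ethers, then copper-catalysed allylic substitution at the primary carbon of 4; attack at the other allyl terminus would form a quaternary carbon, and the (E) alkene is not touched.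

Step 4
Reactants: 6 triisopropyl[4-geranyl-3,5-bis(methoxymethoxy)phenoxy]silane
Product: 7 4-geranyl-3,5-bis(methoxymethoxy)phenol
Conditions: TBAF, THF, 0 °C; aq NH4Cl
Reagents that add atoms: none
Why: Fluoride desilylation of an aryl silyl ether; MOM acetals and alkenes are inert to fluoride.

Step 5
Reactants: 7 4-geranyl-3,5-bis(methoxymethoxy)phenol
Product: 8 4-geranyl-2-iodo-3,5-bis(methoxymethoxy)phenol
Conditions: I2 (1.0 equiv), NaHCO3, THF–H2O, 0 °C
Reagents that add atoms: iodine, II
Why: Electrophilic aromatic iodination of a trioxygenated phenoxide, which should react far faster than the trisubstituted alkenes; the two ortho positions are equivalent and the para position is blocked, so one equivalent should give a single mono-iodide.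

Step 6
Reactants: 8 4-geranyl-2-iodo-3,5-bis(methoxymethoxy)phenol
Product: 9 ethyl 3-geranyl-6-hydroxy-2,4-bis(methoxymethoxy)benzoate
Conditions: Pd(OAc)2 (5 mol%), Xantphos (6 mol%), CO (1 atm), EtOH, Et3N, DMF, 70 °C
Reagents that add atoms: carbon monoxide, [C-]#[O+]; ethanol, CCO
Why: Palladium-catalysed alkoxycarbonylation of an aryl iodide (oxidative addition, CO insertion, ethanolysis); the free phenol is tolerated and no allyl ether is yet present to intercept the arylpalladium species.

Step 7
Reactants: 10 isovanillin
Product: 11 4-methoxy-3-(methoxymethoxy)benzaldehyde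
Conditions: MOMCl, i-Pr2NEt, CH2Cl2, 0 °C → rt
Reagents that add atoms: chloromethyl methyl ether, COCCl
Why: Standard MOM protection of a phenol, giving ring B the same protecting group as ring A.

Step 8
Reactants: 11 4-methoxy-3-(methoxymethoxy)benzaldehyde
Product: 12 ethyl (2E)-3-[4-methoxy-3-(methoxymethoxy)phenyl]prop-2-enoate
Conditions: (EtO)2P(O)CH2CO2Et, NaH, THF, 0 °C → rt
Reagents that add atoms: triethyl phosphonoacetate, CCOC(=O)CP(=O)(OCC)OCC
Why: Horner–Wadsworth–Emmons olefination of an aryl aldehyde with a stabilised phosphonate, which should give the (E) cinnamate.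

Step 9
Reactants: 12 ethyl (2E)-3-[4-methoxy-3-(methoxymethoxy)phenyl]prop-2-enoate
Product: 13 (2E)-3-[4-methoxy-3-(methoxymethoxy)phenyl]prop-2-en-1-ol
Conditions: i-Bu2AlH (2.2 equiv), CH2Cl2, −78 °C; aq potassium sodium tartrate
Reagents that add atoms: none
Why: 1,2-Reduction of an unsaturated ester to the allylic alcohol by an aluminium hydride, with the alkene geometry kept.

Step 10
Reactants: 13 (2E)-3-[4-methoxy-3-(methoxymethoxy)phenyl]prop-2-en-1-ol
Product: 14 ethyl (2E)-3-[4-methoxy-3-(methoxymethoxy)phenyl]prop-2-en-1-yl carbonate
Conditions: ClCO2Et, pyridine, CH2Cl2, 0 °C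
Reagents that add atoms: ethyl chloroformate, CCOC(=O)Cl
Why: Acylation of a primary alcohol to the carbonate, the leaving group used for iridium allyl chemistry; the ethyl group matches the ester of 9.

Step 11
Reactants: 9 ethyl 3-geranyl-6-hydroxy-2,4-bis(methoxymethoxy)benzoate; 14 ethyl (2E)-3-[4-methoxy-3-(methoxymethoxy)phenyl]prop-2-en-1-yl carbonate
Product: 16 ethyl 3-geranyl-2,4-bis(methoxymethoxy)-6-({(1S)-1-[4-methoxy-3-(methoxymethoxy)phenyl]prop-2-en-1-yl}oxy)benzoate, via lithium aryloxide 15 (not isolated)
Conditions: LiN(SiMe3)2 (1.0 equiv), THF, 0 °C; then 14 (1.2 equiv), [Ir(cod)Cl]2 (2 mol%), L (4 mol%, pre-activated with n-PrNH2), THF, rt → 40 °C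
Reagents that add atoms: none
Why: Iridium-catalysed asymmetric allylic etherification: the cyclometalated iridium–phosphoramidite complex ionises 14 to a π-allyl species and the aryloxide 15 attacks the aryl-bearing terminus to give the branched ether; the ligand selects the face and sets C2 as (S), and liberated ethoxide can only exchange the ethyl ester with itself.

Step 12
Reactants: 16 ethyl 3-geranyl-2,4-bis(methoxymethoxy)-6-({(1S)-1-[4-methoxy-3-(methoxymethoxy)phenyl]prop-2-en-1-yl}oxy)benzoate
Product: 17 2-(1-ethoxyethenyl)-4-geranyl-3,5-bis(methoxymethoxy)phenyl (1S)-1-[4-methoxy-3-(methoxymethoxy)phenyl]prop-2-en-1-yl ether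
Conditions: Cp2TiMe2 (3 equiv), toluene–THF, 65 °C, dark; filtration through basic alumina
Reagents that add atoms: dimethyltitanocene, C[Ti](C)(C1C=CC=C1)C1C=CC=C1
Why: Petasis methylenation: Cp2TiMe2 loses methane to give Cp2Ti=CH2, which converts the ester carbonyl into the 1-ethoxyvinyl group through an oxatitanacyclobutane; the reagent is neither acidic nor basic, so the ionisable O1–C2 bond, the MOM ethers and the C2 centre should be left alone.

Step 13
Reactants: 17 2-(1-ethoxyethenyl)-4-geranyl-3,5-bis(methoxymethoxy)phenyl (1S)-1-[4-methoxy-3-(methoxymethoxy)phenyl]prop-2-en-1-yl ether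
Product: 18 (2S)-4-ethoxy-6-geranyl-5,7-bis(methoxymethoxy)-2-[4-methoxy-3-(methoxymethoxy)phenyl]-2H-chromene
Conditions: second-generation Grubbs catalyst RuCl2(=CHPh)(PCy3)(H2IMes) (10 mol%), toluene (0.005 M), 60 °C, argon stream
Reagents that add atoms: none
Why: This is a ring-closing olefin metathesis of an alkenyl enol ether, the known way from ester-derived acyclic enol ethers to cyclic enol ethers. The ruthenium benzylidene exchanges with the monosubstituted vinyl group on C2, the only unhindered alkene, to place the alkylidene on C3. That alkylidene adds across the 1-ethoxyvinyl group with C3 bonding to C4 and ruthenium to the CH2 terminus, and cycloreversion of the ruthenacyclobutane forms C3=C4 and releases Ru=CH2, which leaves as ethylene. Ring C closes as a six-membered ring from a 1,7-diene with both new sp2 carbons in the ring, and the O1–C8a–C4a edge of ring A holds the two alkenes cis so the closure costs little entropy. No stereocentre is formed; the C2 centre from step 11 is a spectator and stays (S) as long as ruthenium hydride species do not migrate the allylic double bond, which moderate temperature and short reaction time should prevent. The step needs chemoselectivity among four alkenes: the two trisubstituted geranyl alkenes engage slowly and could only close strained bridged rings across ring A, and the 1,1-disubstituted enol ether is too hindered to take up ruthenium first and so acts only as the intramolecular acceptor. High dilution and removal of ethylene suppress cross-metathesis dimers. The product is a trisubstituted enol ether conjugated with ring A and should not re-open.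

Step 14
Reactants: 18 (2S)-4-ethoxy-6-geranyl-5,7-bis(methoxymethoxy)-2-[4-methoxy-3-(methoxymethoxy)phenyl]-2H-chromene
Product: 20 (2S)-6-geranyl-5,7-dihydroxy-2-(3-hydroxy-4-methoxyphenyl)chroman-4-one, via tris-MOM flavanone 19 (not isolated)
Conditions: HCl (3 M aq), MeOH–THF, 0 °C → 40 °C
Reagents that add atoms: water, O
Why: Acid hydrolysis: C3 of the enol ether is protonated and water adds at C4 to give the ketone 19, after which the three MOM acetals are cleaved; the flavanone is formed and deprotected without meeting base, so the retro-oxa-Michael path to racemisation is closed and C2 should stay (S).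

## Compound list

1 | phloroglucinol | Oc1cc(O)cc(O)c1 | starting material
2 | 3,5-bis(methoxymethoxy)phenol | COCOc1cc(O)cc(OCOC)c1 | intermediate
3 | [3,5-bis(methoxymethoxy)phenoxy]triisopropylsilane | COCOc1cc(OCOC)cc(O[Si](C(C)C)(C(C)C)C(C)C)c1 | intermediate
4 | geranyl bromide, (2E)-1-bromo-3,7-dimethylocta-2,6-diene | CC(C)=CCC/C(C)=C/CBr | starting material
5 | [2,6-bis(methoxymethoxy)-4-(triisopropylsilyloxy)phenyl]lithium | [Li]c1c(OCOC)cc(O[Si](C(C)C)(C(C)C)C(C)C)cc1OCOC | intermediate (not isolated)
6 | triisopropyl[4-geranyl-3,5-bis(methoxymethoxy)phenoxy]silane | CC(C)[Si](Oc1cc(OCOC)c(C/C=C(\C)CCC=C(C)C)c(OCOC)c1)(C(C)C)C(C)C | intermediate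
7 | 4-geranyl-3,5-bis(methoxymethoxy)phenol | Oc1cc(OCOC)c(C/C=C(\C)CCC=C(C)C)c(OCOC)c1 | intermediate
8 | 4-geranyl-2-iodo-3,5-bis(methoxymethoxy)phenol | Oc1cc(OCOC)c(C/C=C(\C)CCC=C(C)C)c(OCOC)c1I | intermediate
9 | ethyl 3-geranyl-6-hydroxy-2,4-bis(methoxymethoxy)benzoate | CCOC(=O)c1c(O)cc(OCOC)c(C/C=C(\C)CCC=C(C)C)c1OCOC | intermediate
10 | isovanillin, 3-hydroxy-4-methoxybenzaldehyde | COc1ccc(C=O)cc1O | starting material
11 | 4-methoxy-3-(methoxymethoxy)benzaldehyde | COCOc1cc(C=O)ccc1OC | intermediate
12 | ethyl (2E)-3-[4-methoxy-3-(methoxymethoxy)phenyl]prop-2-enoate | CCOC(=O)/C=C/c1ccc(OC)c(OCOC)c1 | intermediate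
13 | (2E)-3-[4-methoxy-3-(methoxymethoxy)phenyl]prop-2-en-1-ol | OC/C=C/c1ccc(OC)c(OCOC)c1 | intermediate
14 | ethyl (2E)-3-[4-methoxy-3-(methoxymethoxy)phenyl]prop-2-en-1-yl carbonate | CCOC(=O)OC/C=C/c1ccc(OC)c(OCOC)c1 | intermediate
15 | lithium 2-(ethoxycarbonyl)-4-geranyl-3,5-bis(methoxymethoxy)phenolate | [Li+].CCOC(=O)c1c([O-])cc(OCOC)c(C/C=C(\C)CCC=C(C)C)c1OCOC | intermediate (not isolated)
16 | ethyl 3-geranyl-2,4-bis(methoxymethoxy)-6-({(1S)-1-[4-methoxy-3-(methoxymethoxy)phenyl]prop-2-en-1-yl}oxy)benzoate | C=C[C@H](Oc1cc(OCOC)c(C/C=C(\C)CCC=C(C)C)c(OCOC)c1C(=O)OCC)c1ccc(OC)c(OCOC)c1 | intermediate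
17 | 2-(1-ethoxyethenyl)-4-geranyl-3,5-bis(methoxymethoxy)phenyl (1S)-1-[4-methoxy-3-(methoxymethoxy)phenyl]prop-2-en-1-yl ether | C=C[C@H](Oc1cc(OCOC)c(C/C=C(\C)CCC=C(C)C)c(OCOC)c1C(=C)OCC)c1ccc(OC)c(OCOC)c1 | intermediate
18 | (2S)-4-ethoxy-6-geranyl-5,7-bis(methoxymethoxy)-2-[4-methoxy-3-(methoxymethoxy)phenyl]-2H-chromene | CCOC1=C[C@@H](c2ccc(OC)c(OCOC)c2)Oc2cc(OCOC)c(C/C=C(\C)CCC=C(C)C)c(OCOC)c12 | intermediate
19 | (2S)-6-geranyl-5,7-bis(methoxymethoxy)-2-[4-methoxy-3-(methoxymethoxy)phenyl]chroman-4-one | COc1ccc([C@@H]2CC(=O)c3c(cc(OCOC)c(C/C=C(\C)CCC=C(C)C)c3OCOC)O2)cc1OCOC | intermediate (not isolated)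
20 | (2S)-6-geranyl-5,7-dihydroxy-2-(3-hydroxy-4-methoxyphenyl)chroman-4-one | COc1ccc([C@@H]2CC(=O)c3c(cc(O)c(C/C=C(\C)CCC=C(C)C)c3O)O2)cc1O | target

## Step count and risk

Total: 14 steps. Longest linear sequence: 10 steps (steps 1–6 and 11–14, from phloroglucinol). The ring B branch (steps 7–10) joins at step 11.

**Step 13 (key step).** The ring closure may stall, because the enol ether acceptor is 1,1-disubstituted and flanked by two ortho substituents. A stalled catalyst decays to ruthenium hydride species that migrate the allylic double bond and erode C2. The fallback sets out from 16 and returns at 18. The olefinic ester is treated with the reduced titanium ethylidene reagent (TiCl4, Zn, PbCl2 cat., TMEDA, CH3CHBr2, THF). A stoichiometric titanium alkylidene formed at the vinyl group olefinates the ester carbonyl intramolecularly, closing ring C by carbonyl–olefin metathesis without 17 and without ruthenium. No new compound is made.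

**Step 11.** Branched selectivity and enantiopurity may be lost through reversible ionisation of the electron-rich cinnamyl system, and the ortho-ester aryloxide, chelated to lithium, may attack slowly. The fallback sets out from 11 and 9 and returns at 16.
- Vinylmagnesium bromide adds to 11 to give racemic 1-[4-methoxy-3-(methoxymethoxy)phenyl]prop-2-en-1-ol F1.
- Sharpless kinetic resolution (Ti(Oi-Pr)4, D-(−)-diisopropyl tartrate, t-BuOOH) should, by the usual facial rule, consume the (S) alcohol as the erythro epoxy alcohol (R)-[4-methoxy-3-(methoxymethoxy)phenyl][(2S)-oxiran-2-yl]methanol F3 and leave (1R)-1-[4-methoxy-3-(methoxymethoxy)phenyl]prop-2-en-1-ol F2.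
- Mitsunobu reaction of F2 with phenol 9 (PPh3, diisopropyl azodicarboxylate, toluene, 0 °C) forms the O1–C2 bond with inversion to give 16.

**Step 12.** Methylenation of the doubly ortho-substituted benzoate may be incomplete, and prolonged heating could start a Claisen shift of the allyl aryl ether. The fallback makes the enol ether from a ketone; it sets out from 8 and 14 and returns at 19, and so at 20.
- Stille coupling of 8 with tributyl(1-ethoxyvinyl)stannane (Pd(PPh3)4, toluene, 90 °C) gives 2-(1-ethoxyethenyl)-4-geranyl-3,5-bis(methoxymethoxy)phenol F4. This is not isolated; dilute HCl on work-up hydrolyses it to 1-[3-geranyl-6-hydroxy-2,4-bis(methoxymethoxy)phenyl]ethan-1-one F5.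
- The lithium aryloxide of this ketone, lithium 2-acetyl-4-geranyl-3,5-bis(methoxymethoxy)phenolate F6, is etherified with 14 under the conditions of step 11. The product is 1-[3-geranyl-2,4-bis(methoxymethoxy)-6-({(1S)-1-[4-methoxy-3-(methoxymethoxy)phenyl]prop-2-en-1-yl}oxy)phenyl]ethan-1-one F7.
- TBSOTf and Et3N convert F7 into the silyl enol ether tert-butyl{[1-(3-geranyl-2,4-bis(methoxymethoxy)-6-{[(1S)-1-[4-methoxy-3-(methoxymethoxy)phenyl]prop-2-en-1-yl]oxy}phenyl)ethenyl]oxy}dimethylsilane F8.
- Ring-closing metathesis as in step 13 gives (2S)-4-(tert-butyldimethylsilyloxy)-6-geranyl-5,7-bis(methoxymethoxy)-2-[4-methoxy-3-(methoxymethoxy)phenyl]-2H-chromene F9. The acid of step 14 converts F9 into 19 and then 20.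

**Step 14.** The acid needed for the slower 7-O and 3'-O MOM groups may cyclise the geranyl chain onto a flanking phenol, or open the O1–C2 bond reversibly through the para-methoxybenzylic cation and erode C2. The fallback sets out from 18 and returns at 20. It separates the two events. Oxalic acid in wet THF at rt hydrolyses only the enol ether, and 19 is isolated. The MOM ethers are then removed without protic acid, by ZnBr2 and n-PrSH in CH2Cl2 at 0 °C for a few minutes. No new compound is made.

**Step 5.** Iodine may be captured by the geranyl alkenes, with a neighbouring MOM oxygen closing a ring, or a second iodination may occur. The fallback sets out from 7 and returns at 9, and uses no electrophilic halogen. Magnesium-mediated ortho-formylation (MgCl2, Et3N, paraformaldehyde, MeCN, reflux) gives 3-geranyl-6-hydroxy-2,4-bis(methoxymethoxy)benzaldehyde F10. Carbene-catalysed oxidative esterification (triazolium salt, DBU, 3,3',5,5'-tetra-tert-butyldiphenoquinone, EtOH, rt) then gives 9 directly.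

## Further compounds

F0 | step 13 | none | none
F1 | step 11 | racemic 1-[4-methoxy-3-(methoxymethoxy)phenyl]prop-2-en-1-ol | C=CC(O)c1ccc(OC)c(OCOC)c1
F2 | step 11 | (1R)-1-[4-methoxy-3-(methoxymethoxy)phenyl]prop-2-en-1-ol | C=C[C@@H](O)c1ccc(OC)c(OCOC)c1
F3 | step 11 | (R)-[4-methoxy-3-(methoxymethoxy)phenyl][(2S)-oxiran-2-yl]methanol | O[C@H](c1ccc(OC)c(OCOC)c1)[C@@H]1CO1
F4 | step 12 | 2-(1-ethoxyethenyl)-4-geranyl-3,5-bis(methoxymethoxy)phenol | C=C(OCC)c1c(O)cc(OCOC)c(C/C=C(\C)CCC=C(C)C)c1OCOC
F5 | step 12 | 1-[3-geranyl-6-hydroxy-2,4-bis(methoxymethoxy)phenyl]ethan-1-one | CC(=O)c1c(O)cc(OCOC)c(C/C=C(\C)CCC=C(C)C)c1OCOC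
F6 | step 12 | lithium 2-acetyl-4-geranyl-3,5-bis(methoxymethoxy)phenolate | [Li+].CC(=O)c1c([O-])cc(OCOC)c(C/C=C(\C)CCC=C(C)C)c1OCOC
F7 | step 12 | 1-[3-geranyl-2,4-bis(methoxymethoxy)-6-({(1S)-1-[4-methoxy-3-(methoxymethoxy)phenyl]prop-2-en-1-yl}oxy)phenyl]ethan-1-one | C=C[C@H](Oc1cc(OCOC)c(C/C=C(\C)CCC=C(C)C)c(OCOC)c1C(C)=O)c1ccc(OC)c(OCOC)c1
F8 | step 12 | tert-butyl{[1-(3-geranyl-2,4-bis(methoxymethoxy)-6-{[(1S)-1-[4-methoxy-3-(methoxymethoxy)phenyl]prop-2-en-1-yl]oxy}phenyl)ethenyl]oxy}dimethylsilane | C=C[C@H](Oc1cc(OCOC)c(C/C=C(\C)CCC=C(C)C)c(OCOC)c1C(=C)O[Si](C)(C)C(C)(C)C)c1ccc(OC)c(OCOC)c1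
F9 | step 12 | (2S)-4-(tert-butyldimethylsilyloxy)-6-geranyl-5,7-bis(methoxymethoxy)-2-[4-methoxy-3-(methoxymethoxy)phenyl]-2H-chromene | CC(C)(C)[Si](C)(C)OC1=C[C@@H](c2ccc(OC)c(OCOC)c2)Oc2cc(OCOC)c(C/C=C(\C)CCC=C(C)C)c(OCOC)c12
F0 | step 14 | none | none
F10 | step 5 | 3-geranyl-6-hydroxy-2,4-bis(methoxymethoxy)benzaldehyde | O=Cc1c(O)cc(OCOC)c(C/C=C(\C)CCC=C(C)C)c1OCOC
A1 | alternative 1 | triisopropyl[4-geranyl-3,5-bis(methoxymethoxy)phenoxy]silane (same substance as 6) | CC(C)[Si](Oc1cc(OCOC)c(C/C=C(\C)CCC=C(C)C)c(OCOC)c1)(C(C)C)C(C)C
A2 | alternative 1 | [4-(chloromethyl)-3,5-bis(methoxymethoxy)phenoxy]triisopropylsilane | ClCc1c(OCOC)cc(O[Si](C(C)C)(C(C)C)C(C)C)cc1OCOC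
A3 | alternative 1 | 6-methylhept-5-en-1-yne | C#CCCC=C(C)C
A4 | alternative 1 | [(1E)-2,6-dimethylhepta-1,5-dien-1-yl]dimethylalane | C[Al](C)/C=C(\C)CCC=C(C)C
A5 | alternative 2 | (2S)-6-geranyl-5,7-dihydroxy-2-[4-methoxy-3-(methoxymethoxy)phenyl]chroman-4-one | COc1ccc([C@@H]2CC(=O)c3c(cc(O)c(C/C=C(\C)CCC=C(C)C)c3O)O2)cc1OCOC
A6 | alternative 2 | 2-geranyl-1-methoxy-1,3-bis(trimethylsilyloxy)buta-1,3-diene | C=C(O[Si](C)(C)C)C(C/C=C(\C)CCC=C(C)C)=C(OC)O[Si](C)(C)C
A7 | alternative 2 | (2S)-2-[4-methoxy-3-(methoxymethoxy)phenyl]-5-(phenylsulfinyl)-2,3-dihydro-4H-pyran-4-one | COc1ccc([C@@H]2CC(=O)C(S(=O)c3ccccc3)=CO2)cc1OCOC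
A8 | alternative 3 | (2S)-5,7-bis(tert-butyldimethylsilyloxy)-2-[3-(tert-butyldimethylsilyloxy)-4-methoxyphenyl]-6-geranylchroman-4-one | COc1ccc([C@@H]2CC(=O)c3c(cc(O[Si](C)(C)C(C)(C)C)c(C/C=C(\C)CCC=C(C)C)c3O[Si](C)(C)C(C)(C)C)O2)cc1O[Si](C)(C)C(C)(C)C
A9 | alternative 3 | 1-{4,6-bis(tert-butyldimethylsilyloxy)-2-[(3-(tert-butyldimethylsilyloxy)-4-methoxyphenyl)methoxy]-5-geranylphenyl}-2-diazoethan-1-one | [N-]=[N+]=CC(=O)c1c(OCc2ccc(OC)c(O[Si](C)(C)C(C)(C)C)c2)cc(O[Si](C)(C)C(C)(C)C)c(C/C=C(\C)CCC=C(C)C)c1O[Si](C)(C)C(C)(C)C
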